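**Retrosynthetic overview**
1. The target comes from the 7E-olefinic 11,12-epoxy-4-hydroxy cembran-16,3-olide by a final singlet-oxygen (Schenck) ene reaction, which installs the C8 hydroperoxide and moves the olefin to C6=C7.
2. The 14-membered carbocycle is closed at C6–C7 (sp3–sp2) by a proposed copper hydride/palladium hydroalkenylative macrocyclisation of a vinyl carbinol onto an (E)-alkenyl bromide; the oxirane comes from an ent-Shi epoxidation of the C11=C12 olefin just before.
3. The C12–C13 bond comes from a chemoselective B-alkyl Suzuki–Miyaura union of a west lactone (vinyl group → alkylborane) with an east (1E,5E)-1-bromo-6-iodo-diene.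
4. West fragment: the δ-lactone with C3/C4 arises from a Sharpless epoxidation followed by 6-exo epoxide opening by an amide oxygen; C1 from a rhodium-catalysed asymmetric vinylation of 5,6-dihydropyran-2-one, C15 by trans methylation, C4/C5/C18 from a formyl ylide.
5. East fragment: pent-4-yn-1-ol by carboalumination/bromination, Corey–Fuchs/methylation and hydrozirconation/iodination. Rings form in the order δ-lactone, oxirane, 14-membered carbocycle.

Convention (one assumption): macrocycles are named with cembrane locants (C1 = ring CH carrying C15, the CH(CH3) of the lactone; C3 = lactone O–CH; C4 = C(OH)CH3; C11/C12 = oxirane carbons; C16 = lactone C=O; C17–C20 = methyls on C15, C4, C8, C12), and the Why lines use the same locants for the corresponding carbons of earlier intermediates.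

**Route**

Step 1
Reactants: 1 5,6-dihydro-2H-pyran-2-one; 2 potassium vinyltrifluoroborate
Product: 3 (R)-4-vinyltetrahydro-2H-pyran-2-one
Conditions: [Rh(cod)2]PF6 (3 mol%), (R)-BINAP (3.3 mol%), toluene/H2O 4:1, 105 °C
Reagents that add atoms: none
Why: Rhodium-catalysed asymmetric 1,4-addition (Hayashi–Miyaura type), in which the (R)-BINAP–rhodium–vinyl species inserts one enantioface of the enoate and water protonates the oxa-π-allyl rhodium, setting the ring CH stereocentre (later C1).

Step 2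
Reactants: 3 (R)-4-vinyltetrahydro-2H-pyran-2-one
Product: 5 (3S,4S)-3-methyl-4-vinyltetrahydro-2H-pyran-2-one, via lithium enolate 4 (not isolated)
Conditions: LiN(iPr)2 (1.05 equiv), THF, −78 °C; then MeI, −78 to −40 °C
Reagents that add atoms: iodomethane CI
Why: Kinetic alkylation of the lactone lithium enolate, where iodomethane attacks anti to the adjacent vinyl group and gives the 3,4-trans lactone (later C15, S), which is also the thermodynamically preferred epimer.

Step 3
Reactants: 5 (3S,4S)-3-methyl-4-vinyltetrahydro-2H-pyran-2-one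
Product: 6 (2S,3S)-5-hydroxy-2-methyl-1-(pyrrolidin-1-yl)-3-vinylpentan-1-one
Conditions: pyrrolidine (3 equiv), THF, 50 °C
Reagents that add atoms: pyrrolidine C1CCNC1
Why: Aminolysis of the δ-lactone gives an open hydroxy amide that does not relactonise under neutral conditions and whose carbonyl oxygen serves as the internal nucleophile in step 9; no stereocentre is touched.

Step 4
Reactants: 6 (2S,3S)-5-hydroxy-2-methyl-1-(pyrrolidin-1-yl)-3-vinylpentan-1-one
Product: 7 (3S,4S)-4-methyl-5-oxo-5-(pyrrolidin-1-yl)-3-vinylpentanal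
Conditions: Dess–Martin periodinane (1.2 equiv), CH2Cl2, 0 °C to rt
Reagents that add atoms: none
Why: Dess–Martin oxidation of the primary alcohol to the aldehyde under near-neutral conditions that leave the stereocentres and the terminal alkene untouched.

Step 5
Reactants: 8 bromoethane
Product: 9 ethyltriphenylphosphonium bromide
Conditions: PPh3, toluene, 110 °C (sealed tube)
Reagents that add atoms: triphenylphosphine c1ccc(cc1)P(c1ccccc1)c1ccccc1
Why: SN2 quaternisation of triphenylphosphine by the primary bromide (phosphonium salt formation).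

Step 6
Reactants: 9 ethyltriphenylphosphonium bromide; 10 ethyl formate
Product: 12 2-(triphenyl-λ5-phosphanylidene)propanal, via ethylidenetriphenylphosphorane 11 (not isolated)
Conditions: KOtBu (2.1 equiv), THF, 0 °C; then HCO2Et, 0 °C to rt
Reagents that add atoms: none
Why: Ylide formation, C-formylation by ethyl formate (Claisen-type acylation of a phosphorus ylide) and deprotonation of the acylphosphonium by the second equivalent of base give the stabilised formyl ylide.

Step 7
Reactants: 7 (3S,4S)-4-methyl-5-oxo-5-(pyrrolidin-1-yl)-3-vinylpentanal; 12 2-(triphenyl-λ5-phosphanylidene)propanal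
Product: 13 (2E,5S,6S)-2,6-dimethyl-7-oxo-7-(pyrrolidin-1-yl)-5-vinylhept-2-enal
Conditions: toluene, 80 °C
Reagents that add atoms: none
Why: Wittig olefination with a stabilised ylide, which is (E)-selective (>95:5) for the trisubstituted enal and does not disturb the amide or its α-stereocentre.

Step 8
Reactants: 13 (2E,5S,6S)-2,6-dimethyl-7-oxo-7-(pyrrolidin-1-yl)-5-vinylhept-2-enal
Product: 14 (2S,3S,5E)-7-hydroxy-2,6-dimethyl-1-(pyrrolidin-1-yl)-3-vinylhept-5-en-1-one
Conditions: NaBH4, CeCl3·7H2O, MeOH, −20 °C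
Reagents that add atoms: none
Why: Luche 1,2-reduction of the enal to the (E)-allylic alcohol; amide and alkenes are inert.

Step 9
Reactants: 14 (2S,3S,5E)-7-hydroxy-2,6-dimethyl-1-(pyrrolidin-1-yl)-3-vinylhept-5-en-1-one
Product: 16 (3S,4S,6R)-6-[(2S)-1,2-dihydroxypropan-2-yl]-3-methyl-4-vinyltetrahydro-2H-pyran-2-one, via epoxy alcohol 15 (not isolated)
Conditions: Ti(OiPr)4 (20 mol%), L-(+)-DIPT (24 mol%), tBuOOH (2 equiv), 4 Å MS, CH2Cl2, −20 °C; then CSA (1.1 equiv), H2O (5 equiv), 0 °C to rt
Reagents that add atoms: tert-butyl hydroperoxide CC(C)(C)OO; water O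
Why: Sharpless asymmetric epoxidation (L-(+)-tartrate gives the (2S,3S)-epoxy alcohol and ignores the isolated vinyl group) followed by acid-promoted 6-exo attack of the amide oxygen on the secondary epoxide carbon with inversion and hydrolysis of the iminium ether, which forms the δ-lactone and sets C3 (R) and C4 (S) in the anti relationship.

Step 10
Reactants: 17 pent-4-yn-1-ol
Product: 19 (E)-5-bromo-4-methylpent-4-en-1-ol, via alkenylalane 18 (not isolated)
Conditions: AlMe3 (3 equiv), Cp2ZrCl2 (25 mol%), CH2Cl2, 0 °C to rt; then NBS, THF, −78 to 0 °C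
Reagents that add atoms: trimethylaluminium C[Al](C)C; N-bromosuccinimide O=C1CCC(=O)N1Br
Why: Negishi zirconium-catalysed syn-carboalumination places the methyl on the internal alkyne carbon, and bromodealumination proceeds with retention to the (E)-alkenyl bromide.

Step 11
Reactants: 19 (E)-5-bromo-4-methylpent-4-en-1-ol
Product: 20 (E)-5-bromo-4-methylpent-4-enal
Conditions: Dess–Martin periodinane (1.2 equiv), CH2Cl2, rt
Reagents that add atoms: none
Why: Dess–Martin oxidation of the primary alcohol; the alkenyl bromide is inert.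

Step 12
Reactants: 20 (E)-5-bromo-4-methylpent-4-enal
Product: 21 (5E)-1,1,6-tribromo-5-methylhexa-1,5-diene
Conditions: CBr4 (2 equiv), PPh3 (4 equiv), CH2Cl2, 0 °C
Reagents that add atoms: carbon tetrabromide BrC(Br)(Br)Br
Why: Corey–Fuchs (Ramirez) dibromoolefination of the aldehyde.

Step 13
Reactants: 21 (5E)-1,1,6-tribromo-5-methylhexa-1,5-diene
Product: 23 (E)-1-bromo-2-methylhept-1-en-5-yne, via lithium acetylide 22 (not isolated)
Conditions: n-BuLi (2.05 equiv), THF, −78 °C; then MeI, −78 °C to rt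
Reagents that add atoms: iodomethane CI
Why: Second stage of the Corey–Fuchs alkyne synthesis (bromine–lithium exchange and rearrangement to the lithium acetylide) with in situ methylation; the geminal dibromide exchanges far faster than the trisubstituted alkenyl bromide at −78 °C.

Step 14
Reactants: 23 (E)-1-bromo-2-methylhept-1-en-5-yne
Product: 25 (1E,5E)-1-bromo-6-iodo-2-methylhepta-1,5-diene, via alkenylzirconocene 24 (not isolated)
Conditions: Cp2Zr(H)Cl (2.5 equiv), THF, 50 °C; then I2, 0 °C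
Reagents that add atoms: iodine II
Why: Hydrozirconation (syn addition; with excess reagent zirconium equilibrates to the less hindered, methyl-bearing alkyne carbon) and iodinolysis with retention give the (E)-2-iodo-2-alkene.

Step 15
Reactants: 16 (3S,4S,6R)-6-[(2S)-1,2-dihydroxypropan-2-yl]-3-methyl-4-vinyltetrahydro-2H-pyran-2-one; 25 (1E,5E)-1-bromo-6-iodo-2-methylhepta-1,5-diene
Product: 27 (3S,4R,6R)-4-[(3E,7E)-8-bromo-3,7-dimethylocta-3,7-dien-1-yl]-6-[(2S)-1,2-dihydroxypropan-2-yl]-3-methyltetrahydro-2H-pyran-2-one, via alkylborane 26 (not isolated)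
Conditions: 9-BBN dimer (1.6 equiv), THF, 0 °C to rt; then 25 (1.1 equiv), Pd(dppf)Cl2 (5 mol%), AsPh3 (10 mol%), K3PO4 (3 M aq, 3 equiv), DMF, rt
Reagents that add atoms: none
Why: B-alkyl Suzuki–Miyaura coupling: anti-Markovnikov hydroboration of the only alkene of 16 (the hydroxyls are tolerated with excess borane, transient O-borinates being hydrolysed by the aqueous base), then oxidative addition at C–I much faster than at C–Br and coupling with retention of the E geometry form the C12–C13 bond.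

Step 16
Reactants: 27 (3S,4R,6R)-4-[(3E,7E)-8-bromo-3,7-dimethylocta-3,7-dien-1-yl]-6-[(2S)-1,2-dihydroxypropan-2-yl]-3-methyltetrahydro-2H-pyran-2-one
Product: 28 (2R)-2-{(2R,4R,5S)-4-[(3E,7E)-8-bromo-3,7-dimethylocta-3,7-dien-1-yl]-5-methyl-6-oxotetrahydro-2H-pyran-2-yl}-2-hydroxypropanal
Conditions: IBX (1.5 equiv), DMSO, rt
Reagents that add atoms: none
Why: IBX oxidation converts the primary alcohol of the 1,2-diol to the aldehyde without glycol cleavage, and the fully substituted α-carbon cannot epimerise (the descriptor changes only through CIP priorities).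

Step 17
Reactants: 28 (2R)-2-{(2R,4R,5S)-4-[(3E,7E)-8-bromo-3,7-dimethylocta-3,7-dien-1-yl]-5-methyl-6-oxotetrahydro-2H-pyran-2-yl}-2-hydroxypropanal
Product: 29 (3S,4R,6R)-4-[(3E,7E)-8-bromo-3,7-dimethylocta-3,7-dien-1-yl]-6-[(2S)-2-hydroxybut-3-en-2-yl]-3-methyltetrahydro-2H-pyran-2-one
Conditions: Ph3PCH3Br (2.6 equiv), KN(SiMe3)2 (2.5 equiv), THF, −78 to 0 °C
Reagents that add atoms: methyltriphenylphosphonium bromide C[P+](c1ccccc1)(c1ccccc1)c1ccccc1.[Br-]
Why: Wittig methylenation of the aldehyde (excess ylide also covers the tertiary hydroxyl) is fast at low temperature, faster than α-ketol rearrangement or attack on the lactone, and gives the vinyl carbinol.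

Step 18
Reactants: 29 (3S,4R,6R)-4-[(3E,7E)-8-bromo-3,7-dimethylocta-3,7-dien-1-yl]-6-[(2S)-2-hydroxybut-3-en-2-yl]-3-methyltetrahydro-2H-pyran-2-one
Product: 30 (3S,4R,6R)-4-{2-[(2S,3S)-3-[(E)-4-bromo-3-methylbut-3-en-1-yl]-2-methyloxiran-2-yl]ethyl}-6-[(2S)-2-hydroxybut-3-en-2-yl]-3-methyltetrahydro-2H-pyran-2-one
Conditions: ent-Shi ketone (L-fructose-derived, 30 mol%), KHSO5 (as Oxone, 1.5 equiv), K2CO3, Bu4NHSO4 (cat.), MeCN/CH2(OMe)2/aq Na2B4O7 buffer, 0 °C
Reagents that add atoms: potassium peroxymonosulfate [K+].[O-]S(=O)(=O)OO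
Why: Shi asymmetric epoxidation, in which the chiral dioxirane attacks the electron-rich (E)-trisubstituted C11=C12 olefin through the spiro transition state on the face that gives the (11S,12S)-oxirane, while the bromoalkene and the terminal vinyl group are too electron-poor to react.

Step 19
Reactants: 30 (3S,4R,6R)-4-{2-[(2S,3S)-3-[(E)-4-bromo-3-methylbut-3-en-1-yl]-2-methyloxiran-2-yl]ethyl}-6-[(2S)-2-hydroxybut-3-en-2-yl]-3-methyltetrahydro-2H-pyran-2-one
Product: 31 (1R,3R,4S,7E,11S,12S,15S)-11,12-epoxy-4-hydroxycembr-7-en-16,3-olide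
Conditions: Cu(OAc)2 (10 mol%), DTBM-SEGPHOS (11 mol%), [Pd(cinnamyl)Cl]2 (5 mol%), BrettPhos (11 mol%), Me(MeO)2SiH (3 equiv), NaOSiMe3 (2 equiv), THF, 45 °C, 30 added over 12 h (2 mM final); aq NH4F work-up
Reagents that add atoms: none
Why: Proposed new method: a ligated copper hydride (from Cu(OAc)2, DTBM-SEGPHOS and the silane) inserts the terminal olefin in the anti-Markovnikov sense, the primary alkylcopper transmetalates to the alkenylpalladium bromide formed by oxidative addition of the (E)-alkenyl bromide to zerovalent palladium, and C(sp3)–C(sp2) reductive elimination closes the 14-membered ring at C6–C7 with retention of the E geometry while NaOSiMe3 and silane regenerate the copper hydride; the closest known reactions are the intermolecular dual copper hydride/palladium anti-Markovnikov hydroarylation and hydroalkenylation of terminal olefins and the two-step hydroboration/B-alkyl Suzuki–Miyaura macrocyclisation, and a macrocyclising version of the dual-catalytic reaction has not been shown.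

Step 20
Reactants: 31 (1R,3R,4S,7E,11S,12S,15S)-11,12-epoxy-4-hydroxycembr-7-en-16,3-olide
Product: 32 (1R,3R,4S,6E,8R,11S,12S,15S)-11,12-epoxy-8-hydroperoxy-4-hydroxycembr-6-en-16,3-olide
Conditions: O2, tetraphenylporphyrin (1 mol%), CH2Cl2, white LED, −20 °C
Reagents that add atoms: dioxygen O=O
Why: Schenck ene reaction, in which singlet oxygen attacks the only olefin from the exposed peripheral face of the macrocycle, bonds to the tertiary C8 and abstracts a syn allylic hydrogen at C6 on the more crowded side of the olefin (cis effect), shifting the double bond to 6E and setting C8 (R) under substrate control that is expected but unproven; the C8 epimer and the 8(19)-ene-7-hydroperoxide are the by-products to separate.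

**Compound list**
1 | 5,6-dihydro-2H-pyran-2-one | O=C1C=CCCO1 | starting material
2 | potassium vinyltrifluoroborate | C=C[B-](F)(F)F.[K+] | starting material
3 | (R)-4-vinyltetrahydro-2H-pyran-2-one | C=C[C@H]1CC(=O)OCC1 | intermediate
4 | lithium (4S)-4-vinyl-5,6-dihydro-4H-pyran-2-olate (lithium enolate of 3) | C=C[C@@H]1CCOC(O[Li])=C1 | intermediate
5 | (3S,4S)-3-methyl-4-vinyltetrahydro-2H-pyran-2-one | C[C@@H]1C(=O)OCC[C@H]1C=C | intermediate
6 | (2S,3S)-5-hydroxy-2-methyl-1-(pyrrolidin-1-yl)-3-vinylpentan-1-one | C[C@H](C(=O)N1CCCC1)[C@@H](CCO)C=C | intermediate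
7 | (3S,4S)-4-methyl-5-oxo-5-(pyrrolidin-1-yl)-3-vinylpentanal | C[C@H](C(=O)N1CCCC1)[C@@H](CC=O)C=C | intermediate
8 | bromoethane | CCBr | starting material
9 | ethyltriphenylphosphonium bromide | CC[P+](c1ccccc1)(c1ccccc1)c1ccccc1.[Br-] | intermediate
10 | ethyl formate | CCOC=O | starting material
11 | ethylidenetriphenylphosphorane | CC=P(c1ccccc1)(c1ccccc1)c1ccccc1 | intermediate
12 | 2-(triphenyl-λ5-phosphanylidene)propanal | CC(C=O)=P(c1ccccc1)(c1ccccc1)c1ccccc1 | intermediate
13 | (2E,5S,6S)-2,6-dimethyl-7-oxo-7-(pyrrolidin-1-yl)-5-vinylhept-2-enal | C[C@H](C(=O)N1CCCC1)[C@@H](C/C=C(\C)C=O)C=C | intermediate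
14 | (2S,3S,5E)-7-hydroxy-2,6-dimethyl-1-(pyrrolidin-1-yl)-3-vinylhept-5-en-1-one | C[C@H](C(=O)N1CCCC1)[C@@H](C/C=C(\C)CO)C=C | intermediate
15 | (2S,3S)-4-[(2S,3S)-3-(hydroxymethyl)-3-methyloxiran-2-yl]-2-methyl-1-(pyrrolidin-1-yl)-3-vinylbutan-1-one | C[C@H](C(=O)N1CCCC1)[C@@H](C[C@@H]1O[C@@]1(C)CO)C=C | intermediate
16 | (3S,4S,6R)-6-[(2S)-1,2-dihydroxypropan-2-yl]-3-methyl-4-vinyltetrahydro-2H-pyran-2-one | C[C@@H]1C(=O)O[C@H](C[C@H]1C=C)[C@@](C)(O)CO | intermediate
17 | pent-4-yn-1-ol | C#CCCCO | starting material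
18 | (E)-[5-(dimethylalumanyloxy)-2-methylpent-1-en-1-yl]dimethylalumane | C[Al](C)/C=C(\C)CCCO[Al](C)C | intermediate
19 | (E)-5-bromo-4-methylpent-4-en-1-ol | OCCC/C(C)=C/Br | intermediate
20 | (E)-5-bromo-4-methylpent-4-enal | O=CCC/C(C)=C/Br | intermediate
21 | (5E)-1,1,6-tribromo-5-methylhexa-1,5-diene | BrC(Br)=CCC/C(C)=C/Br | intermediate
22 | [(5E)-6-bromo-5-methylhex-5-en-1-yn-1-yl]lithium | [Li]C#CCC/C(C)=C/Br | intermediate
23 | (E)-1-bromo-2-methylhept-1-en-5-yne | CC#CCC/C(C)=C/Br | intermediate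
24 | [(2E,6E)-7-bromo-6-methylhepta-2,6-dien-2-yl]chlorobis(cyclopentadienyl)zirconium | C/C(=C\CC/C(C)=C/Br)[Zr](Cl)(C1C=CC=C1)C1C=CC=C1 | intermediate
25 | (1E,5E)-1-bromo-6-iodo-2-methylhepta-1,5-diene | I/C(C)=C/CC/C(C)=C/Br | intermediate
26 | (3S,4R,6R)-4-[2-(9-borabicyclo[3.3.1]nonan-9-yl)ethyl]-6-[(2S)-1,2-dihydroxypropan-2-yl]-3-methyltetrahydro-2H-pyran-2-one | C[C@@H]1C(=O)O[C@H](C[C@H]1CCB1C2CCCC1CCC2)[C@@](C)(O)CO | intermediate
27 | (3S,4R,6R)-4-[(3E,7E)-8-bromo-3,7-dimethylocta-3,7-dien-1-yl]-6-[(2S)-1,2-dihydroxypropan-2-yl]-3-methyltetrahydro-2H-pyran-2-one | C[C@@H]1C(=O)O[C@H](C[C@H]1CC/C(C)=C/CC/C(C)=C/Br)[C@@](C)(O)CO | intermediate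
28 | (2R)-2-{(2R,4R,5S)-4-[(3E,7E)-8-bromo-3,7-dimethylocta-3,7-dien-1-yl]-5-methyl-6-oxotetrahydro-2H-pyran-2-yl}-2-hydroxypropanal | C[C@@H]1C(=O)O[C@H](C[C@H]1CC/C(C)=C/CC/C(C)=C/Br)[C@@](C)(O)C=O | intermediate
29 | (3S,4R,6R)-4-[(3E,7E)-8-bromo-3,7-dimethylocta-3,7-dien-1-yl]-6-[(2S)-2-hydroxybut-3-en-2-yl]-3-methyltetrahydro-2H-pyran-2-one | C[C@@H]1C(=O)O[C@H](C[C@H]1CC/C(C)=C/CC/C(C)=C/Br)[C@@](C)(O)C=C | intermediate
30 | (3S,4R,6R)-4-{2-[(2S,3S)-3-[(E)-4-bromo-3-methylbut-3-en-1-yl]-2-methyloxiran-2-yl]ethyl}-6-[(2S)-2-hydroxybut-3-en-2-yl]-3-methyltetrahydro-2H-pyran-2-one | C[C@@H]1C(=O)O[C@H](C[C@H]1CC[C@]1(C)O[C@H]1CC/C(C)=C/Br)[C@@](C)(O)C=C | intermediate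
31 | (1R,3R,4S,7E,11S,12S,15S)-11,12-epoxy-4-hydroxycembr-7-en-16,3-olide | C[C@@H]1C(=O)O[C@@H]2C[C@H]1CC[C@]1(C)O[C@H]1CC/C(C)=C/CC[C@]2(C)O | intermediate
32 | (1R,3R,4S,6E,8R,11S,12S,15S)-11,12-epoxy-8-hydroperoxy-4-hydroxycembr-6-en-16,3-olide (CNP0297487.3) | C[C@@H]1C(=O)O[C@@H]2C[C@H]1CC[C@]1(C)O[C@H]1CC[C@@](C)(OO)/C=C/C[C@]2(C)O | target

**Step count**
Total steps: 20. Longest linear sequence: 13 steps (1–4, 7–9, 15–20).

**Steps most likely to fail**

Step 17. The α-hydroxy aldehyde 28 can undergo base-induced α-ketol rearrangement, and the ylide can enolise the lactone. The fallback sets out from 27 and comes back at 29. Both hydroxyls of 27 are silylated (Et3SiOTf, 2,6-lutidine, CH2Cl2, −78 °C) to the bis(triethylsilyl) ether F1. Swern conditions ((COCl)2, DMSO, −78 to −30 °C; Et3N) cleave and oxidise only the primary silyl ether and give the α-(triethylsilyloxy) aldehyde F2, which has no free hydroxyl and cannot rearrange. Wittig methylenation gives the silyl-protected vinyl carbinol F3, and Bu4NF/AcOH (THF, 0 °C) returns 29.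

Step 19. This is the proposed macrocyclisation; the risks are protodecupration to the ethyl carbinol by the neighbouring tertiary hydroxyl, Heck-type closure and oligomerisation. The fallback uses known chemistry, sets out from 30 and comes back at 31. Hydroboration of the vinyl carbinol with 9-BBN dimer (THF, rt, excess to cover the hydroxyl) gives the alkylborane F4, which is not isolated but added by syringe pump (final 1 mM) to Pd(dppf)Cl2, AsPh3 and Cs2CO3 in DMF/THF/H2O at 50 °C. This intramolecular B-alkyl Suzuki–Miyaura coupling with the (E)-alkenyl bromide closes the same C6–C7 bond with retention of geometry.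

Step 20. Both the site of hydrogen abstraction (C6 versus the C19 methyl) and the face of attack at C8 depend on substrate control and cannot be guaranteed. The fallback sets out from 31 and comes back at 32, and replaces the free carbinol by a different control element. The C4 hydroxyl is silylated (Et3SiOTf, 2,6-lutidine, CH2Cl2, −78 °C) to the C4 triethylsilyl ether F5. Its bulky silyloxy group removes the hydroxyl hydrogen bond, shields the ring face syn to it and enlarges the substituent next to C6, which is intended to steer abstraction to the C6 methylene. Photooxygenation (O2, tetraphenylporphyrin, hν, CH2Cl2, −20 °C) gives the silylated hydroperoxide F6, and Bu4NF/AcOH (THF, 0 °C) removes the silyl group to give 32. This fallback is a weaker remedy than the other two, since it still relies on the ene reaction.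

**Further compounds**
F1 | step 17 | (3S,4R,6R)-4-[(3E,7E)-8-bromo-3,7-dimethylocta-3,7-dien-1-yl]-6-[(2S)-1,2-bis(triethylsilyloxy)propan-2-yl]-3-methyltetrahydro-2H-pyran-2-one | C[C@@H]1C(=O)O[C@H](C[C@H]1CC/C(C)=C/CC/C(C)=C/Br)[C@@](C)(O[Si](CC)(CC)CC)CO[Si](CC)(CC)CC
F2 | step 17 | (2R)-2-{(2R,4R,5S)-4-[(3E,7E)-8-bromo-3,7-dimethylocta-3,7-dien-1-yl]-5-methyl-6-oxotetrahydro-2H-pyran-2-yl}-2-(triethylsilyloxy)propanal | C[C@@H]1C(=O)O[C@H](C[C@H]1CC/C(C)=C/CC/C(C)=C/Br)[C@@](C)(O[Si](CC)(CC)CC)C=O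
F3 | step 17 | (3S,4R,6R)-4-[(3E,7E)-8-bromo-3,7-dimethylocta-3,7-dien-1-yl]-3-methyl-6-[(2S)-2-(triethylsilyloxy)but-3-en-2-yl]tetrahydro-2H-pyran-2-one | C[C@@H]1C(=O)O[C@H](C[C@H]1CC/C(C)=C/CC/C(C)=C/Br)[C@@](C)(O[Si](CC)(CC)CC)C=C
F4 | step 19 | (3S,4R,6R)-6-[(2S)-4-(9-borabicyclo[3.3.1]nonan-9-yl)-2-hydroxybutan-2-yl]-4-{2-[(2S,3S)-3-[(E)-4-bromo-3-methylbut-3-en-1-yl]-2-methyloxiran-2-yl]ethyl}-3-methyltetrahydro-2H-pyran-2-one | C[C@@H]1C(=O)O[C@H](C[C@H]1CC[C@]1(C)O[C@H]1CC/C(C)=C/Br)[C@@](C)(O)CCB1C2CCCC1CCC2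
F5 | step 20 | (1R,3R,4S,7E,11S,12S,15S)-11,12-epoxy-4-(triethylsilyloxy)cembr-7-en-16,3-olide | C[C@@H]1C(=O)O[C@@H]2C[C@H]1CC[C@]1(C)O[C@H]1CC/C(C)=C/CC[C@]2(C)O[Si](CC)(CC)CC
F6 | step 20 | (1R,3R,4S,6E,8R,11S,12S,15S)-11,12-epoxy-8-hydroperoxy-4-(triethylsilyloxy)cembr-6-en-16,3-olide | C[C@@H]1C(=O)O[C@@H]2C[C@H]1CC[C@]1(C)O[C@H]1CC[C@@](C)(OO)/C=C/C[C@]2(C)O[Si](CC)(CC)CC
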